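**Two runs.** The noon and autumn runs differ in charge, yet at 20.0 min their G reads 7.8 % and 8.3 %. With D held, I therefore treat G as forming first order in Z (pseudo-first-order).

| flask | Z | D | remark | time |
|---|---|---|---|---|
| noon | 0.10 M (fed, over 30 min) | 11 mM (held) | run made earlier; the fed solution adds 0.20 times the starting volume |  |
| autumn | 0.15 M (fed, over 30 min) | 11 mM (held) | run made earlier; the fed solution adds 0.20 times the starting volume |  |
| Thursday's | 0.20 M (fed, over 30 min) | 11 mM (held) | the fed solution adds 0.20 times the starting volume | 30 min |
| Friday's | 0.20 M | 11 mM | everything together at the start, the whole solution of Z included, so that from the start the volume is larger by 0.20 times the starting volume | 30 min |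

| run | time / min | G / % | Z / % |
|---|---|---|---|
| noon | 2.50 | 0 | 8.0 |
| noon | 8.00 | 1.4 | 24.8 |
| noon | 12.0 | 3.0 | 36.2 |
| noon | 20.0 | 7.8 | 56.6 |
| noon | 30.0 | 16.4 | 79.1 |
| noon | 40.0 | 24.2 | 68.7 |
| autumn | 3.00 | 0.2 | 9.2 |
| autumn | 5.00 | 0.8 | 16.0 |
| autumn | 8.00 | 1.2 | 24.8 |
| autumn | 12.0 | 3.2 | 36.1 |
| autumn | 20.0 | 8.3 | 56.2 |
| autumn | 40.0 | 23.9 | 66.1 |

(scatter of a reading: 0.3 percentage points)

- the flask that ends with the higher amount of G, in percent of the Z charged, or "neither" when 2 percentage points or less lies between them (Thursday's / Friday's / neither)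
- final G, as a percentage of the Z charged, in Thursday's
- final G, as a percentage of the Z charged, in Friday's

- charges are per starting volume, the dose included; the dosed solution carries all of it
- the numbers in the tables scatter by 0.3 percentage points (one standard deviation)
- percentages count the whole charge, also what has not yet gone in

**Net rate.** Between 12.0 min and 20.0 min, noon's G gains 0.00600 min⁻¹ as a fraction of the charge, with mean Z 46.4 % and mean G 5.40 %. Between 30.0 min and 40.0 min, it gains 0.00780 min⁻¹, with mean Z 73.9 % and mean G 20.3 %. Per unit of Z, the later window is slower, and it holds more G. I read this as a forward term on Z minus a return term on G. The two windows give a return constant of 0.0150 min⁻¹ and a forward constant of 0.0147 min⁻¹.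

**Time constant.** The exchange time constant, one over the sum of these two constants, is 33.7 min. The net rate vanishes at a G to Z ratio of 0.978.

**My reckoning.** Friday's starts with its whole charge as Z, so its rate starts at 0.0147 min⁻¹. In Friday's, by 30 min, I reckon that the exchange brings that rate down to 0.410 of its starting value, and the accumulated G is 29.2 %. The share missing at 40.0 min is 7.10 % at noon and 10.0 % in autumn, so it grows with the charge. Scaled to Friday's charge it is 13.3 %. Growing steadily, it costs G about 2.94 %, which leaves 26.2 %. Thursday's stops as its feed ends, so I take noon's 16.4 %.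

**The forecast.** It says Friday's, with 16 % for Thursday's and 27 % for Friday's, on the ground that “Friday's has all Z present for the full 30 min”. Its Friday figure stands above mine.

**The flasks.** Thursday's ends at 16.3 % and Friday's at 26.0 %, so the answer is Friday's.

    Z + Q ⇌ G (K = 85.0 L mol⁻¹, k = 1.40 L mol⁻¹ min⁻¹)
    2 Z → E (k = 0.0310 L mol⁻¹ min⁻¹)
    D ⇌ Q, rate k3*(csat - [Q]) (kL = 12.0 min⁻¹)

**Left longer.** The neighbour is Thursday's left until 2.0 h. At 30.0 min, Thursday's holds G 16.3 % against Z 76.4 %, a ratio of 0.213, which is lower than 0.978. The extra 90.0 min is 2.67 time constants, so I reckon the gap to balance shrinks to 0.0693 of itself and the ratio ends near 0.978. The neighbour ends with G 35.1 % against Z 35.6 %, a ratio of 0.986.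

(The readings were computed with made-up constants; scatter was added.)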